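All runs were computed from invented constants, and the scatter is random.

- Under the proposed steps, substrate, target and the two isomers add up to the charge. So whatever substrate is converted is shared among the products.

| setting | amber | grey | Thursday's | Tuesday's | Wednesday's | Friday's |
|---|---|---|---|---|---|---|
| substrate | 0.70 M | 1.1 M | 0.50 M | 0.50 M | 0.50 M | 0.50 M |
| reagent | 2 M | 2 M | 2.00 M | 2.00 M | 2.00 M | 2.00 M |
| catalyst | 0.55 mM | 0.55 mM | 0.55 mM | 0.55 mM | 0.55 mM | 0.55 mM |
| temperature | 15 °C | 50 °C | 40 °C | 20 °C | 80 °C | 60 °C |
| remark | run made earlier | run made earlier |  |  |  |  |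
| time |  |  | 2.5 h | 2.5 h | 2.5 h | 2.5 h |

- amber (time / h: target / %, substrate / %): 1.33: 38.9, 16.0; 3.00: 37.7, 15.4; 5.00: 38.5, 15.2
- grey (time / min: target / %, substrate / %): 5.00: 32.0, 31.6; 10.0: 29.1, 29.1; 25.0: 26.6, 26.8; 60.0: 26.0, 25.7

(standard deviation of a reading: 0.5 percentage points)

- the flask that comes out highest in amount of target, in percent of the substrate charged, or "all alike" when all lie within 1.5 percentage points (Thursday's / Tuesday's / Wednesday's / Friday's / all alike)
- target at the end, in percent of the substrate charged, Thursday's
- target at the end, in percent of the substrate charged, Tuesday's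
- target at the end, in percent of the substrate charged, Wednesday's
- target at the end, in percent of the substrate charged, Friday's

- steps that have been proposed: substrate + reagent <-> target; substrate + reagent <-> isomer of the product A; target + catalyst <-> isomer of the product B + catalyst; target + catalyst <-> isomer of the product A + catalyst

- Time comes first. The amber run reads 38.9% of target at 1.33 h and 38.5% at 5.00 h. The last two target readings of the grey run differ by 0.6 percentage points. So I treat the new flasks, at 2.5 h, as plateaus.
- At a plateau each proposed step runs equally both ways. I divide forward rate by back rate and time drops out. I divide one such ratio by another and substrate and reagent cancel too. So under this thermodynamic control the target share, target over substrate converted, depends on temperature and not on the charge.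
- The readings give a share of 0.454 in the amber run and 0.350 in the hotter grey run, so the grey share reads lower.
- A straight line of its logarithm against reciprocal temperature gives 0.436 for Tuesday's flask. For Wednesday's flask it gives 0.292, the target share at that temperature.
- Conversion needs a second ratio: converted over substrate left, per molar of reagent left. It reads 3.97 L mol⁻¹ in the amber run and 2.44 L mol⁻¹ in the grey run. The same line gives 3.68 L mol⁻¹ for Tuesday's flask and 1.74 L mol⁻¹ for Wednesday's.
- With reagent held at its charge, Wednesday's flask converts 77.7%. That is the weak link. In my reckoning reagent falls too, by 19.4% of its charge. Subtracting that lowers Wednesday's conversion to 73.7%. Tuesday's goes from 88.0% to 85.1%.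
- Share times conversion gives me 37.1% of target on Tuesday's and 21.5% on Wednesday's, so the cooler flask leads.
- The forecast gives 38.1% for Tuesday's, 31.5% for Thursday's, 26.5% for Friday's and 22.4% for Wednesday's: “The coolest flask, Tuesday's, wins.” Its Tuesday's and Wednesday's figures stand above mine.
- The flasks give 37.9% on Tuesday's, 32.0% on Thursday's, 25.9% on Friday's and 20.8% on Wednesday's, and Tuesday's is highest.

    substrate + reagent ⇌ target (K = 1.57 L mol⁻¹, k = 0.0543 L mol⁻¹ min⁻¹, Ea = 64.0 kJ mol⁻¹, ΔH = −16.0 kJ mol⁻¹)
    substrate + reagent ⇌ isomer of the product A (K = 1.40 L mol⁻¹, k = 7.33 × 10⁻⁴ L mol⁻¹ min⁻¹, Ea = 63.0 kJ mol⁻¹, ΔH = −1.00 kJ mol⁻¹)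
    target + catalyst ⇌ isomer of the product B + catalyst, rate k3*[catalyst]*[target] forward; the back reaction follows from the equilibrium constant (K = 0.340, k = 1150 L mol⁻¹ min⁻¹, Ea = 52.0 kJ mol⁻¹, ΔH = −20.0 kJ mol⁻¹)
    target + catalyst ⇌ isomer of the product A + catalyst, rate k4*[catalyst]*[target] forward; the back reaction follows from the equilibrium constant (k = 119 L mol⁻¹ min⁻¹, Ea = 35.0 kJ mol⁻¹)
    (constants at 20 °C)

- On Wednesday's flask the step from substrate and reagent to target, taken by itself with both directions together, relaxes with a half-life of 0.0399 min, far shorter than the run of 2.5 h. Target there reads 20.8% at 1.25 h and 20.8% at 2.50 h, a share of 0.276 beside my 0.292. The neighbour of Wednesday's flask charged with 2.0 M of substrate keeps 40% of it and holds 16.5% of target, a share of 0.275.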